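## The problem

Irisoquin-C 15 is 2-hydroxy-5-methoxy-3-nonadecyl-1,4-benzoquinone: a single six-membered carbocycle with no stereocentre, so the whole task is regiochemical. Five ring carbons are substituted (carbonyl groups at C1 and C4, a free hydroxyl at C2, the unbranched C19 chain at C3, a methoxy group at C5) and only C6 carries hydrogen. The oxygens at C2 and C5 sit in nearly equivalent positions of a 2,5-dioxygenated quinone, yet one must end as a vinylogous acid and the other as its methyl ester, with the chain beside the hydroxyl; any route through a symmetrically oxygenated ring has to break that symmetry late. The finished quinone is fragile: hydroxide and amines displace the methoxy group, nucleophiles add to the ring, reduction is easy, and 2-hydroxy-3-alkylquinones are degraded by warm alkaline peroxide. The chain carries no function and need only enter as a cheap C19 electrophile. A convergent ring assembly is possible because C2 and C3 are adjacent and bear a heteroatom and the chain, so they can be the two carbons of one alkyne if boron stands in for the hydroxyl. C1 and C4 are para, which is the relationship between the inserted carbon monoxide and the carbene carbon in the benzannulation of a Fischer carbene complex of zerovalent chromium, and C5–C6 is a methoxy-bearing two-carbon unit that an α-metalated enol ether can supply.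

## Retrosynthesis

**15 to 14.** The C2–O bond is cut first: the hydroxyl of 15 is traced to the carbon–boron bond of quinone pinacol boronate 14. Holding the C2 oxygen as boron keeps it distinct from the C5 methoxy group until the last step. The neighbouring option, a 2,5-dialkoxyquinone with one ether to be cleaved selectively, would reopen the symmetry problem. 14 has the same skeleton but lacks the acidic hydroxyl. The forward step must oxidise an sp2 carbon–boron bond without harming a methoxyquinone.

**14 to 13.** The two carbonyl groups are returned to the phenol level, giving para-methoxyphenol 13, in which the C1 hydroxyl and the C4 methoxy group are para. No skeletal bond is cut, but the quinone becomes a benzene ring with the hydroxyl/alkoxy para pattern that a carbene benzannulation delivers. Compared with a hydroquinone dimethyl ether, the free C1 hydroxyl lowers the oxidation potential and fixes which methyl group is lost. The forward oxidation must remove the C4 methyl and leave the C5 methyl and the boronate.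

**13 to 5 and 11 (key disconnection).** Three ring bonds are cut together, C3–C4, C1–C2 and C1–C6, and C1 is returned to a carbonyl ligand. This leaves pentacarbonyl[methoxy(1-methoxyvinyl)carbene]chromium 5, which holds C4, C5, C6 and both methoxy groups, and alkynylboronate 11, which holds C2, C3, boron and the chain. A benzannulation with the terminal alkyne 7 instead would leave hydrogen at C2 and postpone the hydroxyl to a poorly selective quinone functionalisation. The precursors are one acyclic carbene complex and one linear alkyne. The forward step must insert the alkyne so that boron ends next to the carbon derived from carbon monoxide.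

**5 to 1 and 2.** The bond between the carbene carbon (future C4) and C5 and the oxygen–methyl bond at the carbene are cut. This gives methyl vinyl ether 1, metalated at its oxygen-bearing carbon as 3, chromium hexacarbonyl 2, and the acylate 4 formed between them. A cross-coupling or condensation route to the same complex would be longer. The forward sequence asks only that the lithiated enol ether add to a carbonyl ligand and that the acylate be methylated on oxygen.

**11 to 7 and 8, and 7 to 6.** The alkynyl carbon–boron bond is cut to heneicos-1-yne 7 and the isopropoxy pinacol borate 8, by way of acetylide 9 and ate complex 10. The bond between the chain and the alkyne is cut to 1-bromononadecane 6 and a two-carbon acetylide. Both are standard operations, and the only demand is anhydrous handling of the alkynylboronate 11.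

## Roads not taken

Alternative 1: The ring is cut into a four-carbon 1,2-diketone, tricosane-2,3-dione A1, and a two-carbon oxalic diester. In the forward direction the bis-enolate of A1 is acylated twice, forming C3–C4 and C5–C6, and the ring tautomerises to 2,5-dihydroxy-3-nonadecyl-1,4-benzoquinone A2.
- Merits: cheap reagents, no transition metal, and the whole oxygen pattern and the chain appear in one operation. A2 is one O-methylation from the target, so this road is probably the shortest on paper.
- Weak points: A1 has to be made first. An enolisable 1,2-diketone self-condenses under basic conditions, and the hindered internal methylene enolate of A1 must react twice. The decisive step is mono-methylation of A2 at the C5 hydroxyl in the presence of the C2 hydroxyl, which differ only by the neighbouring chain. Sterics point the right way, but the bis-ether and the wrong mono-ether are expected as by-products.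
- Comparison: this road is better in step count and metal economy. The chosen plan sets against it that the C2 and C5 oxygens are never equivalent, so no late selection on a sensitive quinone is needed.

Alternative 2: The ring is cut at C4–C5 and traced to a squarate-derived cyclobutenone, (Z)-4-hydroxy-3-isopropoxy-4-(2-methoxyvinyl)-2-nonadecylcyclobut-2-en-1-one A3. On heating, A3 opens to a dienylketene that closes by 6π electrocyclisation to the hydroquinone 2-isopropoxy-5-methoxy-3-nonadecylbenzene-1,4-diol A4. Oxidation of A4 to the quinone and removal of the isopropyl group would finish the synthesis.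
- Merits: regiochemistry is set by two sequential additions to a squaric diester, the second directed by the vinylogous ester. The thermal rearrangement of A3 is reliable and chromium is avoided. In security of the ring-forming step this road is at least equal to the chosen one, and the step count is similar.
- Weak points: the 2-methoxyvinyl nucleophile needs halogen–lithium or tin–lithium exchange on a precursor that must itself be made. The chain must be added to a squarate as a long-chain organometallic. The quinone derived from A4 again requires cleaving one vinylogous ester (isopropyl) beside another (methyl).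
- Comparison: the chosen plan sets against this a C2 oxygen masked as boron, orthogonal to the methyl ether, and two fragments made by direct deprotonation of commercial compounds.

Alternative 3: The ring is cut at C2–C3 of a resorcylate and traced to methyl 3,5,7-trioxohexacosanoate A5. Base-mediated aldol condensation of the C2 methylene of A5 onto its C7 ketone, followed by dehydration, gives methyl 2,4-dihydroxy-6-nonadecylbenzoate A6.
- Merits: biomimetic, metal-free, and the carbocycle forms with the chain in place from acetate-type building blocks.
- Weak points: the triketoester A5 is hard to handle and can cyclise in other modes (Claisen closure, pyrone formation). A6 has the wrong oxidation pattern: its ester carbon must be removed to give 5-nonadecylbenzene-1,3-diol A7. One of the two equivalent hydroxyls of A7 must then be methylated, and two more oxygens introduced ortho to the chain with only modest regiocontrol.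
- Comparison: ring construction is cheaper here, but the steps after A6 are longer and less selective than in the chosen plan, where every substituent arrives in the ring-forming step.

Key step: step 4

Assumption: the η6-arene tricarbonylchromium complex 12 formed first in step 4 is taken to give up its metal on stirring in air, so that the metal-free phenol 13 is the isolated product.

## Route

Step 1
Reactants: 1 methyl vinyl ether (methoxyethene); 2 chromium hexacarbonyl
Product: 5 pentacarbonyl[methoxy(1-methoxyvinyl)carbene]chromium, via 1-methoxyvinyllithium 3 (not isolated), via lithium acylchromate 4 (not isolated)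
Conditions: 1 (excess), t-BuLi, THF/pentane, −78 to 0 °C; Cr(CO)6, THF, −78 °C to rt; evaporation; Me3OBF4, CH2Cl2, 0 °C; filtration through silica (pentane), Ar, dark
Reagents that add atoms: trimethyloxonium tetrafluoroborate, C[O+](C)C.F[B-](F)(F)F
Why: Oxygen-directed vinylic deprotonation of the enol ether gives an acyl-anion equivalent that adds to a carbonyl ligand of Cr(CO)6, and O-methylation of the acylate by the hard oxonium salt completes a Fischer carbene synthesis; α-substituted alkenyl(alkoxy)carbene complexes are as a rule isolable, unlike the parent vinyl complex.

Step 2
Reactants: 6 1-bromononadecane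
Product: 7 heneicos-1-yne
Conditions: LiC≡CH·H2NCH2CH2NH2, DMSO/THF, 10 °C to rt
Reagents that add atoms: lithium acetylide–ethylenediamine complex, [Li]C#C.NCCN
Why: SN2 alkylation of an acetylide by an unhindered primary bromide in a dipolar aprotic medium; THF keeps the waxy bromide in solution and the diamine-complexed monolithium acetylide does not isomerise the terminal alkyne.

Step 3
Reactants: 7 heneicos-1-yne; 8 2-isopropoxy-4,4,5,5-tetramethyl-1,3,2-dioxaborolane
Product: 11 2-(heneicos-1-yn-1-yl)-4,4,5,5-tetramethyl-1,3,2-dioxaborolane, via lithium heneicos-1-ynide 9 (not isolated), via lithium alkynyl(isopropoxy)borate 10 (not isolated)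
Conditions: n-BuLi, THF, −20 °C; 8, −78 °C; HCl in Et2O, −78 °C to rt; filtration, non-aqueous work-up
Reagents that add atoms: none
Why: Deprotonation of the 1-alkyne, ate-complex formation with the isopropoxy boronate and expulsion of isopropanol by anhydrous acid is the standard borylation of terminal alkynes; the water-free work-up avoids protodeboronation of the alkynylboronate.

Step 4
Reactants: 5 pentacarbonyl[methoxy(1-methoxyvinyl)carbene]chromium; 11 2-(heneicos-1-yn-1-yl)-4,4,5,5-tetramethyl-1,3,2-dioxaborolane
Product: 13 4,5-dimethoxy-3-nonadecyl-2-(4,4,5,5-tetramethyl-1,3,2-dioxaborolan-2-yl)phenol, via arene tricarbonylchromium complex 12 (not isolated)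
Conditions: THF (0.05 M), 45 °C, Ar, dark; then air, rt; rapid chromatography
Reagents that add atoms: none
Why: Thermal loss of one cis carbonyl ligand from 5 lets the alkyne coordinate and insert into the chromium–carbon double bond to give an η3-vinylcarbene (C3–C4), and migratory insertion of a carbonyl ligand then gives an η4-vinylketene (C1–C2). The ketene carbon bonds to the terminal CH2 of the former methoxyvinyl group (C1–C6), and enolisation of the cyclohexadienone gives the phenol as its tricarbonylchromium complex 12, which loses the metal in air. The closest known reaction type is the Dötz benzannulation of alkenyl(alkoxy)carbene complexes with 1-alkynyl pinacol boronates, which gives ortho-borylated para-alkoxyphenols. The six-membered ring closes by 6π electrocyclisation of the metal-bound dienylketene. No stereocentre is formed. The one selectivity needed is the orientation of alkyne insertion: the larger alkyne substituent is placed away from the carbene methoxy group and ends beside the carbon derived from carbon monoxide, and the pinacol boronate, bulkier at the triple bond than an unbranched chain, should take that place, so boron ends at C2 next to the phenol. Phenol formation is favoured over cyclopentannulation or furan formation by chromium, an alkoxycarbene, an alkenyl rather than aryl substituent and a donor solvent at moderate temperature.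

Step 5
Reactants: 13 4,5-dimethoxy-3-nonadecyl-2-(4,4,5,5-tetramethyl-1,3,2-dioxaborolan-2-yl)phenol
Product: 14 5-methoxy-3-nonadecyl-2-(4,4,5,5-tetramethyl-1,3,2-dioxaborolan-2-yl)cyclohexa-2,5-diene-1,4-dione
Conditions: (NH4)2Ce(NO3)6, MeCN/H2O, 0 °C, short contact; extraction, no chromatography
Reagents that add atoms: water, O
Why: Oxidative demethylation of a para-methoxyphenol by tetravalent cerium: the phenoxonium ion is trapped by water at the methoxy-bearing C4 and loses methanol, the C5 methoxy group (not para to a hydroxyl) stays, and the pinacol boronate is expected to survive the brief cold contact as in related quinone boronates.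

Step 6
Reactants: 14 5-methoxy-3-nonadecyl-2-(4,4,5,5-tetramethyl-1,3,2-dioxaborolan-2-yl)cyclohexa-2,5-diene-1,4-dione
Product: 15 irisoquin-C, 2-hydroxy-5-methoxy-3-nonadecylcyclohexa-2,5-diene-1,4-dione
Conditions: NaBO3·4H2O (1.1 equiv), THF/H2O, 0 °C, Ar; then 1 M HCl to pH 3
Reagents that add atoms: sodium perborate (used as the tetrahydrate), [Na+].[Na+].O[B-]1(O)OO[B-](O)(O)OO1
Why: Oxidative hydroxydeboronation: hydroperoxide from the perborate adds to boron, the sp2 carbon migrates from boron to oxygen and the borate ester hydrolyses to the C2 hydroxyl; perborate is the mildest common oxidant for this, and the product forms as its deactivated vinylogous carboxylate, which shields the ring until acidification.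

## Compound list

1 | methyl vinyl ether (methoxyethene) | COC=C | starting material
2 | chromium hexacarbonyl | O=C=[Cr](=C=O)(=C=O)(=C=O)(=C=O)=C=O | starting material
3 | 1-methoxyvinyllithium | [Li]C(=C)OC | intermediate
4 | lithium pentacarbonyl(2-methoxyacryloyl)chromate | [Li+].[O-]C(C(OC)=C)=[Cr](=C=O)(=C=O)(=C=O)(=C=O)=C=O | intermediate
5 | pentacarbonyl[methoxy(1-methoxyvinyl)carbene]chromium | COC(C(OC)=C)=[Cr](=C=O)(=C=O)(=C=O)(=C=O)=C=O | intermediate
6 | 1-bromononadecane | CCCCCCCCCCCCCCCCCCCBr | starting material
7 | heneicos-1-yne | CCCCCCCCCCCCCCCCCCCC#C | intermediate
8 | 2-isopropoxy-4,4,5,5-tetramethyl-1,3,2-dioxaborolane | CC(C)OB1OC(C)(C)C(C)(C)O1 | starting material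
9 | lithium heneicos-1-ynide | CCCCCCCCCCCCCCCCCCCC#C[Li] | intermediate
10 | lithium (heneicos-1-yn-1-yl)(isopropoxy)(pinacolato)borate | [Li+].CCCCCCCCCCCCCCCCCCCC#C[B-]1(OC(C)C)OC(C)(C)C(C)(C)O1 | intermediate
11 | 2-(heneicos-1-yn-1-yl)-4,4,5,5-tetramethyl-1,3,2-dioxaborolane | CCCCCCCCCCCCCCCCCCCC#CB1OC(C)(C)C(C)(C)O1 | intermediate
12 | tricarbonyl[η6-4,5-dimethoxy-3-nonadecyl-2-(4,4,5,5-tetramethyl-1,3,2-dioxaborolan-2-yl)phenol]chromium (metal on the ring face, written as two fragments) | CCCCCCCCCCCCCCCCCCCc1c(B2OC(C)(C)C(C)(C)O2)c(O)cc(OC)c1OC.[Cr](=C=O)(=C=O)=C=O | intermediate
13 | 4,5-dimethoxy-3-nonadecyl-2-(4,4,5,5-tetramethyl-1,3,2-dioxaborolan-2-yl)phenol | CCCCCCCCCCCCCCCCCCCc1c(B2OC(C)(C)C(C)(C)O2)c(O)cc(OC)c1OC | intermediate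
14 | 5-methoxy-3-nonadecyl-2-(4,4,5,5-tetramethyl-1,3,2-dioxaborolan-2-yl)cyclohexa-2,5-diene-1,4-dione | CCCCCCCCCCCCCCCCCCCC1=C(B2OC(C)(C)C(C)(C)O2)C(=O)C=C(OC)C1=O | intermediate
15 | irisoquin-C, 2-hydroxy-5-methoxy-3-nonadecylcyclohexa-2,5-diene-1,4-dione | CCCCCCCCCCCCCCCCCCCC1=C(O)C(=O)C=C(OC)C1=O | target

## Step count and risks

Total step count: 6. Longest linear sequence: 5 steps (6 → 7 → 11 → 13 → 14 → 15); the carbene complex 5 is a one-step side branch.

**Step 4 (key step).** Most likely failure: alkyne insertion with the opposite or with mixed orientation. The boronate is a π-acceptor as well as a bulky group, and its electronic preference need not match the steric one. Thermal decay of the alkenylcarbene complex can also compete with the bimolecular step at high dilution. Fallback: if boron is delivered next to the carbene carbon, the two enol-ether carbons are made to exchange roles. The fallback sets out from chromium hexacarbonyl 2 and alkynylboronate 11. LiC≡CSiMe3 would be added to 2 and the acylate methylated in the same flask with Me3OBF4, as in step 1, to give pentacarbonyl[methoxy((trimethylsilyl)ethynyl)carbene]chromium F1. Conjugate addition of methanol (catalytic NaOMe, MeOH/THF, 0 °C), with loss of the silyl group, should then give pentacarbonyl[methoxy((E)-2-methoxyvinyl)carbene]chromium F2. Benzannulation of F2 with 11 under the conditions of step 4, with the reversed orientation, would give 4,6-dimethoxy-2-nonadecyl-3-(4,4,5,5-tetramethyl-1,3,2-dioxaborolan-2-yl)phenol F3. Oxidation of F3 with (NH4)2Ce(NO3)6 would give quinone boronate 14, where the route is rejoined.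

**Step 6.** Most likely failure: the peroxide nucleophile attacks the quinone ring (conjugate addition, epoxidation, displacement of the methoxy group) in competition with attack at boron. Other risks are slow boron-to-oxygen migration of the electron-poor quinonyl carbon, protodeboronation, and Hooker-type oxidative degradation of the product by excess alkaline peroxide. Fallback: the carbon–boron oxidation is moved to the aromatic level, setting out from 14. Reduction with Na2S2O4 (EtOAc/H2O, rt) would give 5-methoxy-3-nonadecyl-2-(4,4,5,5-tetramethyl-1,3,2-dioxaborolan-2-yl)benzene-1,4-diol F4, an electron-rich aryl boronate with no Michael acceptor. NaBO3·4H2O in degassed THF/H2O should oxidise F4 to 5-methoxy-3-nonadecylbenzene-1,2,4-triol F5, after which excess oxidant is destroyed with Na2SO3. Air or aqueous FeCl3 would then oxidise F5 to 15. Both quinone tautomers available to this triol are the same 2-hydroxy-1,4-quinone, so the route is rejoined at 15 without ambiguity.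

**Step 1.** Most likely failure: acid released from the oxonium salt hydrolyses or oligomerises the enol ether during O-methylation, and the neutral, Michael-accepting complex decomposes during chromatography. Fallback: purification is moved to the salt stage and the carbene is formed by acyl exchange instead of O-alkylation, setting out from acylate 4. Cation exchange with Me4NBr in water would precipitate tetramethylammonium pentacarbonyl(2-methoxyacryloyl)chromate F6, a storable solid that can be recrystallised. Acetyl bromide in CH2Cl2 at −40 °C should convert F6 into pentacarbonyl[acetoxy(1-methoxyvinyl)carbene]chromium F7. Methanol would then displace acetate from F7 at −40 to 0 °C to give 5, which is filtered and taken directly into step 4.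

## Further compounds

F1 | step 4 | pentacarbonyl[methoxy((trimethylsilyl)ethynyl)carbene]chromium | COC(C#C[Si](C)(C)C)=[Cr](=C=O)(=C=O)(=C=O)(=C=O)=C=O
F2 | step 4 | pentacarbonyl[methoxy((E)-2-methoxyvinyl)carbene]chromium | COC(/C=C/OC)=[Cr](=C=O)(=C=O)(=C=O)(=C=O)=C=O
F3 | step 4 | 4,6-dimethoxy-2-nonadecyl-3-(4,4,5,5-tetramethyl-1,3,2-dioxaborolan-2-yl)phenol | CCCCCCCCCCCCCCCCCCCc1c(O)c(OC)cc(OC)c1B2OC(C)(C)C(C)(C)O2
F4 | step 6 | 5-methoxy-3-nonadecyl-2-(4,4,5,5-tetramethyl-1,3,2-dioxaborolan-2-yl)benzene-1,4-diol | CCCCCCCCCCCCCCCCCCCc1c(B2OC(C)(C)C(C)(C)O2)c(O)cc(OC)c1O
F5 | step 6 | 5-methoxy-3-nonadecylbenzene-1,2,4-triol | CCCCCCCCCCCCCCCCCCCc1c(O)c(O)cc(OC)c1O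
F6 | step 1 | tetramethylammonium pentacarbonyl(2-methoxyacryloyl)chromate | C[N+](C)(C)C.[O-]C(C(OC)=C)=[Cr](=C=O)(=C=O)(=C=O)(=C=O)=C=O
F7 | step 1 | pentacarbonyl[acetoxy(1-methoxyvinyl)carbene]chromium | CC(=O)OC(C(OC)=C)=[Cr](=C=O)(=C=O)(=C=O)(=C=O)=C=O
A1 | alternative 1 | tricosane-2,3-dione | CCCCCCCCCCCCCCCCCCCCC(=O)C(=O)C
A2 | alternative 1 | 2,5-dihydroxy-3-nonadecyl-1,4-benzoquinone | CCCCCCCCCCCCCCCCCCCC1=C(O)C(=O)C=C(O)C1=O
A3 | alternative 2 | (Z)-4-hydroxy-3-isopropoxy-4-(2-methoxyvinyl)-2-nonadecylcyclobut-2-en-1-one (racemic) | CCCCCCCCCCCCCCCCCCCC1=C(OC(C)C)C(O)(/C=C\OC)C1=O
A4 | alternative 2 | 2-isopropoxy-5-methoxy-3-nonadecylbenzene-1,4-diol | CCCCCCCCCCCCCCCCCCCc1c(O)c(OC)cc(O)c1OC(C)C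
A5 | alternative 3 | methyl 3,5,7-trioxohexacosanoate | COC(=O)CC(=O)CC(=O)CC(=O)CCCCCCCCCCCCCCCCCCC
A6 | alternative 3 | methyl 2,4-dihydroxy-6-nonadecylbenzoate | CCCCCCCCCCCCCCCCCCCc1cc(O)cc(O)c1C(=O)OC
A7 | alternative 3 | 5-nonadecylbenzene-1,3-diol | CCCCCCCCCCCCCCCCCCCc1cc(O)cc(O)c1
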